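The route rests on cutting the seven-membered enol lactone at its aryl–carbonyl bond and ring A (the cyclohexene) at the bond between the quaternary carbon and the enol carbon. The key step exploits that the methyl carbon on the quaternary centre lies 1,4 to the aromatic C–H that must carry the lactone carbonyl. An alkenylrhodium closes ring A onto a 1,1-disubstituted alkene, rhodium walks from the nascent methyl carbon to that arene carbon, and CO2 is captured there. The precursor is an acyclic 2-boryl-1-ethoxytriene bearing a 1,4-dimethoxynaphthalene. Acid then closes the lactone, and oxidation plus hypotaurine complete the thiazinoquinone.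

Key step: step 8

Assumption: the sense of asymmetric induction of the bisphosphine in step 8 cannot be assigned in advance; the route is written for the BDPP enantiomer that gives the (S)-acid.

Step 1
Reactants: 1 1,4-dimethoxynaphthalene
Product: 2 2-(5,8-dimethoxynaphthalen-2-yl)-4,4,5,5-tetramethyl-1,3,2-dioxaborolane
Conditions: [Ir(OMe)(cod)]2 (1.5 mol%), 4,4′-di-tert-butyl-2,2′-bipyridine (3 mol%), B2pin2 (0.7 equiv), hexane, 60 °C
Reagents that add atoms: bis(pinacolato)diboron, CC1(C)OB(OC1(C)C)B1OC(C)(C)C(C)(C)O1
Why: Iridium-catalysed aromatic C–H borylation is sterically controlled, and only C6/C7 (equivalent by symmetry) have neither an ortho substituent nor a peri neighbour, while sub-stoichiometric diboron limits double borylation.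

Step 2
Reactants: 3 2-bromoprop-2-en-1-ol; 4 triethyl orthoacetate
Product: 6 ethyl 4-bromopent-4-enoate, via ketene acetal 5 (not isolated)
Conditions: EtCO2H (5 mol%), 4 (5 equiv, neat), 140 °C, ethanol distilled off
Reagents that add atoms: none
Why: Johnson–Claisen rearrangement, in which the mixed ketene acetal of the allylic alcohol undergoes a [3,3]-sigmatropic shift to the γ,δ-unsaturated ester.

Step 3
Reactants: 6 ethyl 4-bromopent-4-enoate
Product: 8 4-bromopent-4-enal, via aluminium hemiacetal 7 (not isolated)
Conditions: i-Bu2AlH (1.05 equiv), CH2Cl2, −78 °C; aqueous KNaC4H4O6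
Reagents that add atoms: none
Why: Partial ester reduction with i-Bu2AlH stops at the tetrahedral aluminium hemiacetal at −78 °C and releases the aldehyde on work-up.

Step 4
Reactants: 8 4-bromopent-4-enal; 9 ethyltriphenylphosphonium bromide
Product: 13 (5Z)-2-bromo-6-iodohepta-1,5-diene, via ethylidenetriphenylphosphorane 10 (not isolated), via (1-iodoethyl)triphenylphosphonium iodide 11 (not isolated), via (1-iodoethylidene)triphenylphosphorane 12 (not isolated)
Conditions: 9, n-BuLi, THF, 0 °C; I2, −78 °C; NaN(SiMe3)2, −20 °C; then 8, −78 to 23 °C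
Reagents that add atoms: iodine, [I][I]
Why: Stork–Zhao-type Wittig olefination with the α-iodo ylide should give the (Z)-2-iodoalk-2-ene under kinetic control, with iodine and the chain cis.

Step 5
Reactants: 13 (5Z)-2-bromo-6-iodohepta-1,5-diene; 14 tributyl(ethoxyethynyl)stannane
Product: 15 (5Z)-2-bromo-8-ethoxy-6-methylocta-1,5-dien-7-yne
Conditions: Pd(PPh3)4 (5 mol%), CuI (10 mol%), DMF, 23 °C
Reagents that add atoms: none
Why: Stille coupling, in which the alkenyl iodide undergoes oxidative addition well before the 2-bromoalkene and the alkene geometry is retained.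

Step 6
Reactants: 2 2-(5,8-dimethoxynaphthalen-2-yl)-4,4,5,5-tetramethyl-1,3,2-dioxaborolane; 15 (5Z)-2-bromo-8-ethoxy-6-methylocta-1,5-dien-7-yne
Product: 16 6-[(5Z)-8-ethoxy-6-methylocta-1,5-dien-7-yn-2-yl]-1,4-dimethoxynaphthalene
Conditions: Pd(dppf)Cl2 (5 mol%), K3PO4 (3 equiv), 1,4-dioxane/H2O (5:1), 60 °C
Reagents that add atoms: none
Why: Suzuki–Miyaura coupling of the aryl boronate with the 2-bromoalkene, under basic conditions that the acid-labile ynol ether tolerates.

Step 7
Reactants: 16 6-[(5Z)-8-ethoxy-6-methylocta-1,5-dien-7-yn-2-yl]-1,4-dimethoxynaphthalene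
Product: 17 2-[(1Z,3Z)-7-(5,8-dimethoxynaphthalen-2-yl)-1-ethoxy-3-methylocta-1,3,7-trien-2-yl]-4,4,5,5-tetramethyl-1,3,2-dioxaborolane
Conditions: pinacolborane (1.2 equiv), Cp2Zr(H)Cl (5 mol%), Et3N (10 mol%), CH2Cl2, 23 °C
Reagents that add atoms: pinacolborane, B1OC(C)(C)C(C)(C)O1
Why: Zirconium-catalysed syn-hydroboration of a 1-alkoxyalkyne, whose polarisation sends hydride to the oxygen-bearing carbon and boron to the β-carbon (boron trans to ethoxy) while the unactivated alkenes stay untouched.

Step 8
Reactants: 17 2-[(1Z,3Z)-7-(5,8-dimethoxynaphthalen-2-yl)-1-ethoxy-3-methylocta-1,3,7-trien-2-yl]-4,4,5,5-tetramethyl-1,3,2-dioxaborolane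
Product: 19 3-[(1S,2E)-2-(ethoxymethylidene)-1,3-dimethylcyclohex-3-en-1-yl]-5,8-dimethoxynaphthalene-2-carboxylic acid, via cesium carboxylate 18 (not isolated)
Conditions: [Rh(OH)(cod)]2 (5 mol%), BDPP [2,4-bis(diphenylphosphino)pentane, 11 mol%] as the single enantiomer that gives 19, CsF (3 equiv), CO2 (1 atm), 1,4-dioxane, 60 °C; then cold 0.5 M HCl
Reagents that add atoms: carbon dioxide, O=C=O
Why: Proposed new method: fluoride-assisted boron-to-rhodium transmetalation gives an alkenyl species of monovalent rhodium at the enol carbon (ethoxy trans to Rh, so no syn β-alkoxide elimination), which inserts the tethered 1,1-disubstituted alkene by syn-carborhodation, forming the bond to the quaternary carbon and leaving Rh on a neopentyl-type CH2 without β-hydrogen; a 1,4-rhodium shift to the ortho aromatic C–H then turns this CH2 into the methyl group and puts Rh on the arene carbon, where CO2 inserts to give carboxylate 18, and the rhodium carboxylate re-enters the cycle by transmetalation. The closest known reaction types are boron-initiated rhodium-catalysed alkenylative cyclisations, alkyl-to-aryl 1,4-rhodium migration and the rhodium-catalysed carboxylation of arylboronic esters with CO2, which have not been combined on an unactivated 1,1-disubstituted alkene. Ring A closes in the 6-exo-trig mode (the 7-endo mode would need a tertiary benzylic C–Rh bond), and no other ring closes in this step. The quaternary stereocentre is set in the alkene insertion, whose enantiofacial course is controlled by the C2-symmetric bisphosphine on rhodium. The step needs cyclisation before CO2 capture (an intramolecular insertion against a slow bimolecular one at 1 atm), migration to C7–H of the naphthalene rather than to the peri-hindered C5–H or the vinylic C–H next to the ethoxy group (the shifts are reversible and these two give more congested C–Rh bonds), and carboxylation only at the aryl stage (the alkylrhodium shifts faster than it inserts CO2).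

Step 9
Reactants: 19 3-[(1S,2E)-2-(ethoxymethylidene)-1,3-dimethylcyclohex-3-en-1-yl]-5,8-dimethoxynaphthalene-2-carboxylic acid
Product: 21 (S)-dimethoxy enol lactone (ring system of 27 with the quinone as its dimethyl ether and without the thiazine), via cyclic ethoxy acylal 20 (not isolated)
Conditions: camphor-10-sulfonic acid (10 mol%), toluene, 5 Å molecular sieves, 80 °C
Reagents that add atoms: none
Why: Acid-mediated cyclisation of an aryl carboxylic acid onto a protonated enol ether followed by loss of ethanol (the reaction type that turns 2-(alkoxyvinyl)benzoic acids into isocoumarins), here closing the seven-membered ring and regenerating the conjugated dienol ester; the E/Z geometry of 19 is erased at the oxocarbenium stage.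

Step 10
Reactants: 21 (S)-dimethoxy enol lactone
Product: 22 (S)-naphthoquinone enol lactone
Conditions: (NH4)2Ce(NO3)6 (2.5 equiv), MeCN/H2O (2:1), 0 °C
Reagents that add atoms: water, O
Why: Oxidative demethylation of a 1,4-dimethoxyarene by tetravalent cerium, in which the electron-rich dimethoxy ring is oxidised far faster than the dienol ester and the quinone oxygens come from water.

Step 11
Reactants: 22 (S)-naphthoquinone enol lactone; 23 hypotaurine (2-aminoethanesulfinic acid)
Product: 27 CNP0348176.1 (target), via sulfonyl hydroquinone 24 (not isolated), via sulfonyl quinone 25 (not isolated), via thiazine hydroquinone 26 (not isolated)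
Conditions: 23 (1.2 equiv), Co(salen) (5 mol%), O2 (1 atm), MeCN/EtOH/H2O (1:1:1), 23 °C
Reagents that add atoms: none
Why: Oxidative hetero-annulation of a quinone by hypotaurine: the sulfinate should add to the quinone CH that is β to the more electron-poor carbonyl (the one whose aryl carbon is para to the lactone carbonyl), and aerobic re-oxidation, intramolecular amine addition and a second oxidation then give the thiazine 1,1-dioxide, while the largely protonated amine is expected to spare the enol lactone.

Compound list

1 | 1,4-dimethoxynaphthalene | COc1ccc(OC)c2ccccc12 | starting material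
2 | 2-(5,8-dimethoxynaphthalen-2-yl)-4,4,5,5-tetramethyl-1,3,2-dioxaborolane | COc1ccc(OC)c2cc(B3OC(C)(C)C(C)(C)O3)ccc12 | intermediate
3 | 2-bromoprop-2-en-1-ol | OCC(Br)=C | starting material
4 | triethyl orthoacetate | CC(OCC)(OCC)OCC | starting material
5 | 2-bromo-3-[(1-ethoxyethenyl)oxy]prop-1-ene (ketene acetal, not isolated) | C=C(Br)COC(=C)OCC | intermediate
6 | ethyl 4-bromopent-4-enoate | CCOC(=O)CCC(Br)=C | intermediate
7 | diisobutylaluminium 4-bromo-1-ethoxypent-4-en-1-olate (aluminium hemiacetal, not isolated) | CCOC(CCC(Br)=C)O[Al](CC(C)C)CC(C)C | intermediate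
8 | 4-bromopent-4-enal | O=CCCC(Br)=C | intermediate
9 | ethyltriphenylphosphonium bromide | CC[P+](c1ccccc1)(c1ccccc1)c1ccccc1.[Br-] | starting material
10 | ethylidenetriphenylphosphorane (not isolated) | CC=P(c1ccccc1)(c1ccccc1)c1ccccc1 | intermediate
11 | (1-iodoethyl)triphenylphosphonium iodide (not isolated) | CC(I)[P+](c1ccccc1)(c1ccccc1)c1ccccc1.[I-] | intermediate
12 | (1-iodoethylidene)triphenylphosphorane (not isolated) | CC(I)=P(c1ccccc1)(c1ccccc1)c1ccccc1 | intermediate
13 | (5Z)-2-bromo-6-iodohepta-1,5-diene | C=C(Br)CC/C=C(/C)I | intermediate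
14 | tributyl(ethoxyethynyl)stannane | CCOC#C[Sn](CCCC)(CCCC)CCCC | starting material
15 | (5Z)-2-bromo-8-ethoxy-6-methylocta-1,5-dien-7-yne | C=C(Br)CC/C=C(/C)C#COCC | intermediate
16 | 6-[(5Z)-8-ethoxy-6-methylocta-1,5-dien-7-yn-2-yl]-1,4-dimethoxynaphthalene | COc1ccc(OC)c2cc(C(=C)CC/C=C(/C)C#COCC)ccc12 | intermediate
17 | 2-[(1Z,3Z)-7-(5,8-dimethoxynaphthalen-2-yl)-1-ethoxy-3-methylocta-1,3,7-trien-2-yl]-4,4,5,5-tetramethyl-1,3,2-dioxaborolane | CCO/C=C(/B1OC(C)(C)C(C)(C)O1)\C(C)=C/CCC(=C)c1ccc2c(OC)ccc(OC)c2c1 | intermediate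
18 | cesium 3-[(1S,2E)-2-(ethoxymethylidene)-1,3-dimethylcyclohex-3-en-1-yl]-5,8-dimethoxynaphthalene-2-carboxylate (not isolated) | CC1=CCC[C@@](C)(c2cc3c(OC)ccc(OC)c3cc2C(=O)[O-])/C1=C/OCC.[Cs+] | intermediate
19 | 3-[(1S,2E)-2-(ethoxymethylidene)-1,3-dimethylcyclohex-3-en-1-yl]-5,8-dimethoxynaphthalene-2-carboxylic acid | CC1=CCC[C@@](C)(c2cc3c(OC)ccc(OC)c3cc2C(=O)O)/C1=C/OCC | intermediate
20 | cyclic ethoxy acylal: seven-membered lactone with a saturated O–CH(OEt)–CH unit, epimers at these two carbons, quaternary carbon as in 19 (CIP descriptor R there, same spatial arrangement; not isolated) | CCOC1OC(=O)c2cc3c(OC)ccc(OC)c3cc2[C@]2(C)CCC=C(C)C12 | intermediate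
21 | (S)-dimethoxy enol lactone: seven-membered ring O–C(=O)–C2(naphthalene)–C3(naphthalene)–C(CH3)–C(=CH–O), the last two carbons being C1 and C2 of a 3-methylcyclohex-3-ene (ring A), 5,8-dimethoxy on the naphthalene | CC1=CCC[C@]2(C)C1=COC(=O)c1cc3c(OC)ccc(OC)c3cc12 | intermediate
22 | (S)-naphthoquinone enol lactone: 21 with the dimethoxy ring as the 1,4-quinone | CC1=CCC[C@]2(C)C1=COC(=O)c1cc3c(cc12)C(=O)C=CC3=O | intermediate
23 | hypotaurine (2-aminoethanesulfinic acid) | NCCS(=O)O | starting material
24 | (S)-sulfonyl hydroquinone: hydroquinone of 22 with 2-aminoethylsulfonyl on the ring carbon next to the C–OH whose aryl carbon is para to the quaternary-carbon-bearing position (not isolated) | CC1=CCC[C@]2(C)C1=COC(=O)c1cc3c(O)c(S(=O)(=O)CCN)cc(O)c3cc12 | intermediate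
25 | (S)-sulfonyl quinone: quinone form of 24 (not isolated) | CC1=CCC[C@]2(C)C1=COC(=O)c1cc3c(cc12)C(=O)C=C(C3=O)S(=O)(=O)CCN | intermediate
26 | (S)-thiazine hydroquinone: dihydro form of 27 (not isolated) | CC1=CCC[C@]2(C)C1=COC(=O)c1cc3c(O)c4c(NCCS4(=O)=O)c(O)c3cc12 | intermediate
27 | CNP0348176.1, (S)-configured at the quaternary carbon | CC1=CCC[C@]2(C)C1=COC(=O)c1cc3c(cc12)C(=O)C1=C(C3=O)S(=O)(=O)CCN1 | target

Total step count: 11. Longest linear sequence: 10 steps (3 → 6 → 8 → 13 → 15 → 16 → 17 → 19 → 21 → 22 → 27).

Steps most likely to fail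

Step 8. The process at risk is capture of CO2 or of a proton by the alkenyl- or alkylrhodium before the relay is complete, or migration of rhodium to the vinylic C–H beside the ethoxy group, so that the carboxyl group does not reach the arene. The fallback sets out from 2 and 15 and returns at 19: the carboxyl carbon is placed on the arene first and ring A is then closed by a reductive Heck reaction. 2 is coupled with methyl chloroformate (Pd(PPh3)4, K3PO4, toluene, 80 °C) to give methyl 5,8-dimethoxynaphthalene-2-carboxylate F1. Ester-directed ortho-borylation ([Ir(OMe)(cod)]2, P[3,5-(CF3)2C6H3]3, B2pin2, octane, 80 °C) should give the 3-boryl ester F2, the peri-flanked C1–H being spared. Suzuki coupling with 15 under the conditions of step 6 gives the ynol ether ester F3, and hydroboration as in step 7 gives the alkenylboronate ester F4. Iododeboronation with retention (NaOH, I2, THF, 0 °C) gives the alkenyl iodide F5. An enantioselective reductive Heck cyclisation (Pd(OAc)2, (R)-BINAP, HCO2Na, DMF, 80 °C, zerovalent palladium formed in situ) closes ring A, sets the quaternary centre and reduces the neopentyl palladium to the methyl group, giving the cyclised ester F6. LiOH (THF/MeOH/H2O, 40 °C) then gives 19.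

Step 11. The process at risk is poor regiocontrol in the first conjugate addition, which would place sulfur on the wrong quinone carbon, together with aminolysis of the enol lactone. The fallback sets out from 21 and 23 and returns at 25: sulfur is attached by cross-coupling at a defined carbon before the quinone is unveiled. N-Bromosuccinimide (MeCN, 0 °C) should brominate 21 at the dimethoxy-ring CH whose σ-complex places charge on the alkyl-bearing and not on the acyl-bearing carbon of the neighbouring ring, giving the bromide F7. 23 with Boc2O and NaOH gives sodium 2-[(tert-butoxycarbonyl)amino]ethanesulfinate F8. Pd-catalysed sulfinate coupling of the two (Pd2(dba)3, Xantphos, Cs2CO3, toluene, 90 °C) gives the aryl sulfone F9, and (NH4)2Ce(NO3)6 (MeCN/H2O, 0 °C) gives the protected sulfonyl quinone F10. Me3SiOTf and 2,6-lutidine (CH2Cl2, 0 °C), then MeOH, remove the Boc group and give 25, which closes and is oxidised by air to 27 as in step 11.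

Step 9. The process at risk is reversible addition of the acid to the oxocarbenium ion without loss of ethanol, or acid-induced migration of the ring A double bond. The fallback sets out from 19 and returns at 21: 1 M HCl in THF hydrolyses the enol ether to the aldehyde acid F11 (epimers at the formyl-bearing carbon). 2,4,6-Trichlorobenzoyl chloride and Et3N (THF) give the mixed anhydride F12, and DMAP (toluene, 60 °C) then promotes O-acylation of the dienol form to give 21.

Further compounds

F1 | step 8 | methyl 5,8-dimethoxynaphthalene-2-carboxylate | COC(=O)c1ccc2c(OC)ccc(OC)c2c1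
F2 | step 8 | methyl 5,8-dimethoxy-3-(4,4,5,5-tetramethyl-1,3,2-dioxaborolan-2-yl)naphthalene-2-carboxylate | COC(=O)c1cc2c(OC)ccc(OC)c2cc1B1OC(C)(C)C(C)(C)O1
F3 | step 8 | methyl 3-[(5Z)-8-ethoxy-6-methylocta-1,5-dien-7-yn-2-yl]-5,8-dimethoxynaphthalene-2-carboxylate | CCOC#C/C(C)=C\CCC(=C)c1cc2c(OC)ccc(OC)c2cc1C(=O)OC
F4 | step 8 | methyl 3-[(5Z,7Z)-8-ethoxy-6-methyl-7-(4,4,5,5-tetramethyl-1,3,2-dioxaborolan-2-yl)octa-1,5,7-trien-2-yl]-5,8-dimethoxynaphthalene-2-carboxylate | CCO/C=C(/B1OC(C)(C)C(C)(C)O1)\C(C)=C/CCC(=C)c1cc2c(OC)ccc(OC)c2cc1C(=O)OC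
F5 | step 8 | methyl 3-[(5Z,7E)-8-ethoxy-7-iodo-6-methylocta-1,5,7-trien-2-yl]-5,8-dimethoxynaphthalene-2-carboxylate | CCO/C=C(/I)\C(C)=C/CCC(=C)c1cc2c(OC)ccc(OC)c2cc1C(=O)OC
F6 | step 8 | methyl 3-[(1S,2E)-2-(ethoxymethylidene)-1,3-dimethylcyclohex-3-en-1-yl]-5,8-dimethoxynaphthalene-2-carboxylate | CC1=CCC[C@@](C)(c2cc3c(OC)ccc(OC)c3cc2C(=O)OC)/C1=C/OCC
F7 | step 11 | (S)-bromo dimethoxy enol lactone (21 with bromine on the dimethoxy-ring CH next to the C–OMe whose aryl carbon is para to the quaternary-carbon-bearing position) | CC1=CCC[C@]2(C)C1=COC(=O)c1cc3c(OC)c(Br)cc(OC)c3cc12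
F8 | step 11 | sodium 2-[(tert-butoxycarbonyl)amino]ethanesulfinate | CC(C)(C)OC(=O)NCCS(=O)[O-].[Na+]
F9 | step 11 | (S)-aryl sulfone (F7 with 2-[(tert-butoxycarbonyl)amino]ethylsulfonyl in place of bromine) | CC1=CCC[C@]2(C)C1=COC(=O)c1cc3c(OC)c(S(=O)(=O)CCNC(=O)OC(C)(C)C)cc(OC)c3cc12
F10 | step 11 | (S)-N-Boc sulfonyl quinone (N-Boc derivative of 25) | CC1=CCC[C@]2(C)C1=COC(=O)c1cc3c(cc12)C(=O)C=C(C3=O)S(=O)(=O)CCNC(=O)OC(C)(C)C
F11 | step 9 | 3-[(1R)-2-formyl-1,3-dimethylcyclohex-3-en-1-yl]-5,8-dimethoxynaphthalene-2-carboxylic acid (same spatial arrangement at the quaternary carbon as in 19, epimers at the formyl-bearing carbon) | CC1=CCC[C@@](C)(c2cc3c(OC)ccc(OC)c3cc2C(=O)O)C1C=O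
F12 | step 9 | mixed anhydride of F11 with 2,4,6-trichlorobenzoic acid | CC1=CCC[C@@](C)(c2cc3c(OC)ccc(OC)c3cc2C(=O)OC(=O)c2c(Cl)cc(Cl)cc2Cl)C1C=O
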